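**Retrosynthetic overview**
- The target is reached by one global hydrogenolysis of its 21-fold benzyl ether. It has no C–C bond between rings, only seven diaryl ether C–O bonds.
- These C–O bonds are cut one at a time from ring H back to ring A. Each of rings B–G is delivered as a bromo-benzaldehyde: the CHO group is a masked phenol (Baeyer–Villiger oxidation) and, where ortho or para to bromine, also activates C–Br for Cu-catalysed O-arylation. Ring H is a plain aryl bromide.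
- Key C–C construction: the carbon ring of ring A is built de novo by intermolecular Claisen condensation of diethyl malonate with diethyl 3-oxopentanedioate followed by Dieckmann closure, then decarboxylated to phloroglucinol and elaborated to 2,4,6-tris(benzyloxy)phenol.
- Ring order: ring A is the only ring formed, and it is formed first. Rings B, C, D, E, F, G and H come from aromatic building blocks and are attached in that order.

Assumption: the target has no stereocentre or stereoaxis, so it is one achiral compound and no stereocontrol is needed.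
Notation: Bn = benzyl. Rings are lettered A to H from the 2,4,6-trihydroxyphenyl end to the 3,4,5-trihydroxyphenoxy end. "AB-oxy" means the aryloxy group of AB phenol 24, and likewise for longer letter strings.

**Ring A (de novo) and its phenol**

Step 1
Reactants: 1 diethyl malonate; 2 diethyl 3-oxopentanedioate
Product: 4 diethyl 2,4,6-trihydroxybenzene-1,3-dicarboxylate, via acyclic dioxo triester 3 (not isolated)
Conditions: 1 (1.5 equiv), NaOEt (1.5 equiv), EtOH, rt, then EtOH evaporated; 2 (1 equiv) added slowly, neat, 140–145 °C, EtOH distilled off; then cold 2 M HCl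
Reagents that add atoms: none
Why: Intermolecular Claisen condensation in which the sodium enolate of 2 is C-acylated by one ester group of 1 to give 3, followed by Dieckmann closure onto the second malonate ester and enolisation to the aromatic phenoxide salt (EtOH removed), which pulls the equilibria forward; no stereocentre is formed.

Step 2
Reactants: 4 diethyl 2,4,6-trihydroxybenzene-1,3-dicarboxylate
Product: 5 phloroglucinol (benzene-1,3,5-triol)
Conditions: 10% aq. KOH, reflux, N2; then conc. HCl to pH 1, 80 °C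
Reagents that add atoms: none
Why: Ester saponification followed by decarboxylation, which is facile because each carboxyl group is a β-keto acid in the keto tautomer of the ring and is flanked by two ortho hydroxyl groups.

Step 3
Reactants: 5 phloroglucinol
Product: 6 benzene-1,3,5-triyl triacetate
Conditions: Ac2O, pyridine, rt
Reagents that add atoms: acetic anhydride, CC(=O)OC(C)=O
Why: Exhaustive O-acetylation (nucleophilic acyl substitution) masks the ambident triphenol for clean O-benzylation in the next step.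

Step 4
Reactants: 6 benzene-1,3,5-triyl triacetate
Product: 7 1,3,5-tris(benzyloxy)benzene
Conditions: BnCl (3.3 equiv), NaH (6.6 equiv), DMF, H2O (3 equiv, slow addition), 0 °C → rt
Reagents that add atoms: benzyl chloride, ClCc1ccccc1
Why: One-pot deacetylation and Williamson etherification, in which NaOH formed from NaH and water frees each phenoxide at low concentration so that it is O-benzylated at once and the C-benzylation typical of free phloroglucinol is avoided.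

Step 5
Reactants: 7 1,3,5-tris(benzyloxy)benzene
Product: 9 2,4,6-tris(benzyloxy)benzaldehyde, via iminium chloride 8 (not isolated)
Conditions: POCl3 (1.2 equiv), DMF, 0 °C → rt; then ice–water, 50 °C
Reagents that add atoms: N,N-dimethylformamide, CN(C)C=O; water, O
Why: Vilsmeier–Haack formylation of a strongly activated arene whose three free positions are equivalent, stopping at mono-substitution because the iminium group deactivates the ring.

Step 6
Reactants: 9 2,4,6-tris(benzyloxy)benzaldehyde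
Product: 11 2,4,6-tris(benzyloxy)phenol, via aryl formate 10 (not isolated)
Conditions: mCPBA (1.3 equiv), CH2Cl2, 0 °C → rt; aq. NaHCO3 wash; then K2CO3 (0.2 equiv), MeOH/THF, rt, Ar
Reagents that add atoms: 3-chloroperoxybenzoic acid (mCPBA), OOC(=O)c1cccc(Cl)c1
Why: Baeyer–Villiger (Dakin-type) oxidation in which the electron-rich aryl group migrates to give the formate, which is cleaved by base-catalysed methanolysis.

**Building blocks for rings B–H**

Step 7
Reactants: 12 5-bromo-2-hydroxy-3-methoxybenzaldehyde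
Product: 13 5-bromo-2,3-dihydroxybenzaldehyde
Conditions: BBr3 (2.5 equiv), CH2Cl2, −78 °C → rt; then H2O
Reagents that add atoms: none
Why: Lewis-acid cleavage of the aryl methyl ether by BBr3, which leaves the aldehyde and the aryl bromide untouched.

Step 8
Reactants: 13 5-bromo-2,3-dihydroxybenzaldehyde
Product: 14 2,3-bis(benzyloxy)-5-bromobenzaldehyde
Conditions: BnBr (2.4 equiv), K2CO3 (3 equiv), DMF, 60 °C
Reagents that add atoms: benzyl bromide, BrCc1ccccc1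
Why: Williamson etherification of both phenols, with warming to overcome the hydrogen bond between the 2-hydroxyl and the aldehyde.

Step 9
Reactants: 15 5-bromo-1,2,3-trimethoxybenzene
Product: 16 5-bromobenzene-1,2,3-triol
Conditions: BBr3 (3.6 equiv), CH2Cl2, −78 °C → rt; then H2O
Reagents that add atoms: none
Why: Exhaustive BBr3 demethylation of the three aryl methyl ethers, a standard Lewis-acid ether cleavage.

Step 10
Reactants: 16 5-bromobenzene-1,2,3-triol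
Product: 17 5-bromo-1,2,3-tris(benzyloxy)benzene
Conditions: BnBr (3.6 equiv), K2CO3 (4.5 equiv), DMF, N2, 60 °C
Reagents that add atoms: benzyl bromide, BrCc1ccccc1
Why: Threefold Williamson etherification under nitrogen to protect the air-sensitive pyrogallol.

Step 11
Reactants: 17 5-bromo-1,2,3-tris(benzyloxy)benzene
Product: 19 6-bromo-2,3,4-tris(benzyloxy)benzaldehyde, via iminium chloride 18 (not isolated)
Conditions: POCl3 (3 equiv), DMF, 90 °C; then ice–water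
Reagents that add atoms: N,N-dimethylformamide, CN(C)C=O; water, O
Why: Vilsmeier–Haack formylation at the only free ring positions (two equivalent sites, each ortho and para to benzyloxy groups), so the regiochemistry is unambiguous.

Step 12
Reactants: 20 4-bromo-2,6-difluorobenzaldehyde
Product: 21 4-bromo-2,6-bis(benzyloxy)benzaldehyde
Conditions: BnOH (2.2 equiv), NaH (2.3 equiv), THF, 0 °C → 50 °C
Reagents that add atoms: benzyl alcohol, OCc1ccccc1
Why: Twofold SNAr (addition–elimination) by benzyloxide at the fluorides ortho to the aldehyde, which are far better leaving groups than the para bromide.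

**Assembly A → H**

Step 13
Reactants: 11 2,4,6-tris(benzyloxy)phenol; 14 2,3-bis(benzyloxy)-5-bromobenzaldehyde
Product: 22 AB aldehyde [2,3-bis(benzyloxy)-5-[2,4,6-tris(benzyloxy)phenoxy]benzaldehyde]
Conditions: CuI (10 mol %), picolinic acid (20 mol %), K3PO4 (2 equiv), DMSO, 90 °C, Ar
Reagents that add atoms: none
Why: Ullmann-type Cu-catalysed diaryl ether synthesis between a hindered electron-rich phenol and an unhindered aryl bromide, the combination for which the picolinic acid ligand is suited.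

Step 14
Reactants: 22 AB aldehyde
Product: 24 AB phenol [2,3-bis(benzyloxy)-5-[2,4,6-tris(benzyloxy)phenoxy]phenol], via AB formate 23 (not isolated)
Conditions: mCPBA (1.3 equiv), CH2Cl2, 0 °C → rt; aq. NaHCO3 wash; then K2CO3 (0.2 equiv), MeOH/THF, rt, Ar
Reagents that add atoms: 3-chloroperoxybenzoic acid (mCPBA), OOC(=O)c1cccc(Cl)c1
Why: Baeyer–Villiger oxidation of an ortho-alkoxy benzaldehyde (aryl migration), then formate methanolysis.

Step 15
Reactants: 24 AB phenol; 19 6-bromo-2,3,4-tris(benzyloxy)benzaldehyde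
Product: 25 ABC aldehyde [2,3,4-tris(benzyloxy)-6-(AB-oxy)benzaldehyde]
Conditions: CuI (10 mol %), picolinic acid (20 mol %), K3PO4 (2 equiv), DMSO, 90 °C, Ar
Reagents that add atoms: none
Why: Ullmann-type O-arylation in which the ortho-formyl group accelerates substitution of the bromide.

Step 16
Reactants: 25 ABC aldehyde
Product: 27 ABC phenol [2,3,4-tris(benzyloxy)-6-(AB-oxy)phenol], via ABC formate 26 (not isolated)
Conditions: mCPBA (1.3 equiv), CH2Cl2, 0 °C → rt; aq. NaHCO3 wash; then K2CO3 (0.2 equiv), MeOH/THF, rt, Ar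
Reagents that add atoms: 3-chloroperoxybenzoic acid (mCPBA), OOC(=O)c1cccc(Cl)c1
Why: Baeyer–Villiger oxidation of an aldehyde flanked by two oxygen substituents (aryl migration strongly favoured), then formate methanolysis.

Step 17
Reactants: 27 ABC phenol; 21 4-bromo-2,6-bis(benzyloxy)benzaldehyde
Product: 28 ABCD aldehyde [2,6-bis(benzyloxy)-4-(ABC-oxy)benzaldehyde]
Conditions: CuI (15 mol %), picolinic acid (30 mol %), K3PO4 (2 equiv), DMSO, 90 °C, Ar
Reagents that add atoms: none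
Why: Ullmann-type O-arylation of a hindered phenol by an unhindered bromide activated by the para-formyl group.

Step 18
Reactants: 28 ABCD aldehyde
Product: 30 ABCD phenol [2,6-bis(benzyloxy)-4-(ABC-oxy)phenol], via ABCD formate 29 (not isolated)
Conditions: mCPBA (1.3 equiv), CH2Cl2, 0 °C → rt; aq. NaHCO3 wash; then K2CO3 (0.2 equiv), MeOH/THF, rt, Ar
Reagents that add atoms: 3-chloroperoxybenzoic acid (mCPBA), OOC(=O)c1cccc(Cl)c1
Why: Baeyer–Villiger oxidation of a 2,6-dialkoxy-4-aryloxy benzaldehyde (aryl migration), then formate methanolysis.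

Step 19
Reactants: 30 ABCD phenol; 19 6-bromo-2,3,4-tris(benzyloxy)benzaldehyde
Product: 31 ABCDE aldehyde [2,3,4-tris(benzyloxy)-6-(ABCD-oxy)benzaldehyde]
Conditions: 19 (1.5 equiv), CuI (20 mol %), picolinic acid (40 mol %), K3PO4 (2.5 equiv), DMSO/dioxane, 100 °C, Ar
Reagents that add atoms: none
Why: Ullmann-type O-arylation of a phenol flanked by two benzyloxy groups, made feasible by ortho-formyl activation of the bromide and the hindered-substrate ligand.

Step 20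
Reactants: 31 ABCDE aldehyde
Product: 33 ABCDE phenol [2,3,4-tris(benzyloxy)-6-(ABCD-oxy)phenol], via ABCDE formate 32 (not isolated)
Conditions: mCPBA (1.3 equiv), CH2Cl2, 0 °C → rt; aq. NaHCO3 wash; then K2CO3 (0.2 equiv), MeOH/THF, rt, Ar
Reagents that add atoms: 3-chloroperoxybenzoic acid (mCPBA), OOC(=O)c1cccc(Cl)c1
Why: Baeyer–Villiger oxidation as in step 16, then formate methanolysis.

Step 21
Reactants: 33 ABCDE phenol; 21 4-bromo-2,6-bis(benzyloxy)benzaldehyde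
Product: 34 ABCDEF aldehyde [2,6-bis(benzyloxy)-4-(ABCDE-oxy)benzaldehyde]
Conditions: CuI (15 mol %), picolinic acid (30 mol %), K3PO4 (2 equiv), DMSO/dioxane, 90 °C, Ar
Reagents that add atoms: none
Why: Ullmann-type O-arylation of the same kind as step 17.

Step 22
Reactants: 34 ABCDEF aldehyde
Product: 36 ABCDEF phenol [2,6-bis(benzyloxy)-4-(ABCDE-oxy)phenol], via ABCDEF formate 35 (not isolated)
Conditions: mCPBA (1.3 equiv), CH2Cl2, 0 °C → rt; aq. NaHCO3 wash; then K2CO3 (0.2 equiv), MeOH/THF, rt, Ar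
Reagents that add atoms: 3-chloroperoxybenzoic acid (mCPBA), OOC(=O)c1cccc(Cl)c1
Why: Baeyer–Villiger oxidation as in step 18, then formate methanolysis.

Step 23
Reactants: 36 ABCDEF phenol; 19 6-bromo-2,3,4-tris(benzyloxy)benzaldehyde
Product: 37 ABCDEFG aldehyde [2,3,4-tris(benzyloxy)-6-(ABCDEF-oxy)benzaldehyde]
Conditions: 19 (1.5 equiv), CuI (20 mol %), picolinic acid (40 mol %), K3PO4 (2.5 equiv), DMSO/dioxane, 100 °C, Ar
Reagents that add atoms: none
Why: Ullmann-type O-arylation of the same kind as step 19.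

Step 24
Reactants: 37 ABCDEFG aldehyde
Product: 39 ABCDEFG phenol [2,3,4-tris(benzyloxy)-6-(ABCDEF-oxy)phenol], via ABCDEFG formate 38 (not isolated)
Conditions: mCPBA (1.3 equiv), CH2Cl2, 0 °C → rt; aq. NaHCO3 wash; then K2CO3 (0.2 equiv), MeOH/THF, rt, Ar
Reagents that add atoms: 3-chloroperoxybenzoic acid (mCPBA), OOC(=O)c1cccc(Cl)c1
Why: Baeyer–Villiger oxidation as in step 16, then formate methanolysis.

Step 25
Reactants: 39 ABCDEFG phenol; 17 5-bromo-1,2,3-tris(benzyloxy)benzene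
Product: 40 henicosa-O-benzyl octamer [1,2,3-tris(benzyloxy)-5-(ABCDEFG-oxy)benzene]
Conditions: 17 (3 equiv), CuI (20 mol %), picolinic acid (40 mol %), K3PO4 (3 equiv), DMSO/dioxane, 105 °C, Ar
Reagents that add atoms: none
Why: Ullmann-type O-arylation of a hindered phenol with an unhindered aryl bromide, pushed by excess of the cheap bromide.

Step 26
Reactants: 40 henicosa-O-benzyl octamer
Product: 41 CNP0175816.0 (target)
Conditions: H2 (1–4 bar), Pd(OH)2/C, THF/MeOH 1:1, rt; filtered and freeze-dried under Ar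
Reagents that add atoms: none
Why: Catalytic hydrogenolysis cleaves all 21 benzylic C–O bonds while the diaryl ether bonds are inert, and it creates no stereocentre.

**Compound list**

1 | diethyl malonate | CCOC(=O)CC(=O)OCC | starting material
2 | diethyl 3-oxopentanedioate (diethyl acetone-1,3-dicarboxylate) | CCOC(=O)CC(=O)CC(=O)OCC | starting material
3 | triethyl 2,4-dioxopentane-1,3,5-tricarboxylate (acyclic dioxo triester) | CCOC(=O)CC(=O)C(C(=O)OCC)C(=O)CC(=O)OCC | intermediate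
4 | diethyl 2,4,6-trihydroxybenzene-1,3-dicarboxylate | CCOC(=O)c1c(O)cc(O)c(C(=O)OCC)c1O | intermediate
5 | phloroglucinol (benzene-1,3,5-triol) | Oc1cc(O)cc(O)c1 | intermediate
6 | benzene-1,3,5-triyl triacetate | CC(=O)Oc1cc(OC(C)=O)cc(OC(C)=O)c1 | intermediate
7 | 1,3,5-tris(benzyloxy)benzene | c1ccc(COc2cc(OCc3ccccc3)cc(OCc3ccccc3)c2)cc1 | intermediate
8 | N-[2,4,6-tris(benzyloxy)benzylidene]-N-methylmethanaminium chloride | C[N+](C)=Cc1c(OCc2ccccc2)cc(OCc2ccccc2)cc1OCc1ccccc1.[Cl-] | intermediate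
9 | 2,4,6-tris(benzyloxy)benzaldehyde | O=Cc1c(OCc2ccccc2)cc(OCc2ccccc2)cc1OCc1ccccc1 | intermediate
10 | 2,4,6-tris(benzyloxy)phenyl formate | O=COc1c(OCc2ccccc2)cc(OCc2ccccc2)cc1OCc1ccccc1 | intermediate
11 | 2,4,6-tris(benzyloxy)phenol | Oc1c(OCc2ccccc2)cc(OCc2ccccc2)cc1OCc1ccccc1 | intermediate
12 | 5-bromo-2-hydroxy-3-methoxybenzaldehyde | COc1cc(Br)cc(C=O)c1O | starting material
13 | 5-bromo-2,3-dihydroxybenzaldehyde | Oc1cc(Br)cc(C=O)c1O | intermediate
14 | 2,3-bis(benzyloxy)-5-bromobenzaldehyde | O=Cc1cc(Br)cc(OCc2ccccc2)c1OCc1ccccc1 | intermediate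
15 | 5-bromo-1,2,3-trimethoxybenzene | COc1cc(Br)cc(OC)c1OC | starting material
16 | 5-bromobenzene-1,2,3-triol | Oc1cc(Br)cc(O)c1O | intermediate
17 | 5-bromo-1,2,3-tris(benzyloxy)benzene | Brc1cc(OCc2ccccc2)c(OCc2ccccc2)c(OCc2ccccc2)c1 | intermediate
18 | N-[6-bromo-2,3,4-tris(benzyloxy)benzylidene]-N-methylmethanaminium chloride | C[N+](C)=Cc1c(Br)cc(OCc2ccccc2)c(OCc2ccccc2)c1OCc1ccccc1.[Cl-] | intermediate
19 | 6-bromo-2,3,4-tris(benzyloxy)benzaldehyde | O=Cc1c(Br)cc(OCc2ccccc2)c(OCc2ccccc2)c1OCc1ccccc1 | intermediate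
20 | 4-bromo-2,6-difluorobenzaldehyde | O=Cc1c(F)cc(Br)cc1F | starting material
21 | 4-bromo-2,6-bis(benzyloxy)benzaldehyde | O=Cc1c(OCc2ccccc2)cc(Br)cc1OCc1ccccc1 | intermediate
22 | AB aldehyde: 2,3-bis(benzyloxy)-5-[2,4,6-tris(benzyloxy)phenoxy]benzaldehyde | O(Cc6ccccc6)c1cc(OCc6ccccc6)c(Oc2cc(OCc6ccccc6)c(OCc6ccccc6)c(C=O)c2)c(OCc6ccccc6)c1 | intermediate
23 | AB formate: 2,3-bis(benzyloxy)-5-[2,4,6-tris(benzyloxy)phenoxy]phenyl formate | O(Cc6ccccc6)c1cc(OCc6ccccc6)c(Oc2cc(OCc6ccccc6)c(OCc6ccccc6)c(OC=O)c2)c(OCc6ccccc6)c1 | intermediate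
24 | AB phenol: 2,3-bis(benzyloxy)-5-[2,4,6-tris(benzyloxy)phenoxy]phenol | O(Cc6ccccc6)c1cc(OCc6ccccc6)c(Oc2cc(OCc6ccccc6)c(OCc6ccccc6)c(O)c2)c(OCc6ccccc6)c1 | intermediate
25 | ABC aldehyde: 2,3,4-tris(benzyloxy)-6-(AB-oxy)benzaldehyde | O(Cc6ccccc6)c1cc(OCc6ccccc6)c(Oc2cc(OCc6ccccc6)c(OCc6ccccc6)c(Oc3cc(OCc6ccccc6)c(OCc6ccccc6)c(OCc6ccccc6)c3C=O)c2)c(OCc6ccccc6)c1 | intermediate
26 | ABC formate: 2,3,4-tris(benzyloxy)-6-(AB-oxy)phenyl formate | O(Cc6ccccc6)c1cc(OCc6ccccc6)c(Oc2cc(OCc6ccccc6)c(OCc6ccccc6)c(Oc3cc(OCc6ccccc6)c(OCc6ccccc6)c(OCc6ccccc6)c3OC=O)c2)c(OCc6ccccc6)c1 | intermediate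
27 | ABC phenol: 2,3,4-tris(benzyloxy)-6-(AB-oxy)phenol | O(Cc6ccccc6)c1cc(OCc6ccccc6)c(Oc2cc(OCc6ccccc6)c(OCc6ccccc6)c(Oc3cc(OCc6ccccc6)c(OCc6ccccc6)c(OCc6ccccc6)c3O)c2)c(OCc6ccccc6)c1 | intermediate
28 | ABCD aldehyde: 2,6-bis(benzyloxy)-4-(ABC-oxy)benzaldehyde | O(Cc6ccccc6)c1cc(OCc6ccccc6)c(Oc2cc(OCc6ccccc6)c(OCc6ccccc6)c(Oc3cc(OCc6ccccc6)c(OCc6ccccc6)c(OCc6ccccc6)c3Oc3cc(OCc6ccccc6)c(C=O)c(OCc6ccccc6)c3)c2)c(OCc6ccccc6)c1 | intermediate
29 | ABCD formate: 2,6-bis(benzyloxy)-4-(ABC-oxy)phenyl formate | O(Cc6ccccc6)c1cc(OCc6ccccc6)c(Oc2cc(OCc6ccccc6)c(OCc6ccccc6)c(Oc3cc(OCc6ccccc6)c(OCc6ccccc6)c(OCc6ccccc6)c3Oc3cc(OCc6ccccc6)c(OC=O)c(OCc6ccccc6)c3)c2)c(OCc6ccccc6)c1 | intermediate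
30 | ABCD phenol: 2,6-bis(benzyloxy)-4-(ABC-oxy)phenol | O(Cc6ccccc6)c1cc(OCc6ccccc6)c(Oc2cc(OCc6ccccc6)c(OCc6ccccc6)c(Oc3cc(OCc6ccccc6)c(OCc6ccccc6)c(OCc6ccccc6)c3Oc3cc(OCc6ccccc6)c(O)c(OCc6ccccc6)c3)c2)c(OCc6ccccc6)c1 | intermediate
31 | ABCDE aldehyde: 2,3,4-tris(benzyloxy)-6-(ABCD-oxy)benzaldehyde | O(Cc6ccccc6)c1cc(OCc6ccccc6)c(Oc2cc(OCc6ccccc6)c(OCc6ccccc6)c(Oc3cc(OCc6ccccc6)c(OCc6ccccc6)c(OCc6ccccc6)c3Oc3cc(OCc6ccccc6)c(Oc4cc(OCc6ccccc6)c(OCc6ccccc6)c(OCc6ccccc6)c4C=O)c(OCc6ccccc6)c3)c2)c(OCc6ccccc6)c1 | intermediate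
32 | ABCDE formate: 2,3,4-tris(benzyloxy)-6-(ABCD-oxy)phenyl formate | O(Cc6ccccc6)c1cc(OCc6ccccc6)c(Oc2cc(OCc6ccccc6)c(OCc6ccccc6)c(Oc3cc(OCc6ccccc6)c(OCc6ccccc6)c(OCc6ccccc6)c3Oc3cc(OCc6ccccc6)c(Oc4cc(OCc6ccccc6)c(OCc6ccccc6)c(OCc6ccccc6)c4OC=O)c(OCc6ccccc6)c3)c2)c(OCc6ccccc6)c1 | intermediate
33 | ABCDE phenol: 2,3,4-tris(benzyloxy)-6-(ABCD-oxy)phenol | O(Cc6ccccc6)c1cc(OCc6ccccc6)c(Oc2cc(OCc6ccccc6)c(OCc6ccccc6)c(Oc3cc(OCc6ccccc6)c(OCc6ccccc6)c(OCc6ccccc6)c3Oc3cc(OCc6ccccc6)c(Oc4cc(OCc6ccccc6)c(OCc6ccccc6)c(OCc6ccccc6)c4O)c(OCc6ccccc6)c3)c2)c(OCc6ccccc6)c1 | intermediate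
34 | ABCDEF aldehyde: 2,6-bis(benzyloxy)-4-(ABCDE-oxy)benzaldehyde | O(Cc6ccccc6)c1cc(OCc6ccccc6)c(Oc2cc(OCc6ccccc6)c(OCc6ccccc6)c(Oc3cc(OCc6ccccc6)c(OCc6ccccc6)c(OCc6ccccc6)c3Oc3cc(OCc6ccccc6)c(Oc4cc(OCc6ccccc6)c(OCc6ccccc6)c(OCc6ccccc6)c4Oc4cc(OCc6ccccc6)c(C=O)c(OCc6ccccc6)c4)c(OCc6ccccc6)c3)c2)c(OCc6ccccc6)c1 | intermediate
35 | ABCDEF formate: 2,6-bis(benzyloxy)-4-(ABCDE-oxy)phenyl formate | O(Cc6ccccc6)c1cc(OCc6ccccc6)c(Oc2cc(OCc6ccccc6)c(OCc6ccccc6)c(Oc3cc(OCc6ccccc6)c(OCc6ccccc6)c(OCc6ccccc6)c3Oc3cc(OCc6ccccc6)c(Oc4cc(OCc6ccccc6)c(OCc6ccccc6)c(OCc6ccccc6)c4Oc4cc(OCc6ccccc6)c(OC=O)c(OCc6ccccc6)c4)c(OCc6ccccc6)c3)c2)c(OCc6ccccc6)c1 | intermediate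
36 | ABCDEF phenol: 2,6-bis(benzyloxy)-4-(ABCDE-oxy)phenol | O(Cc6ccccc6)c1cc(OCc6ccccc6)c(Oc2cc(OCc6ccccc6)c(OCc6ccccc6)c(Oc3cc(OCc6ccccc6)c(OCc6ccccc6)c(OCc6ccccc6)c3Oc3cc(OCc6ccccc6)c(Oc4cc(OCc6ccccc6)c(OCc6ccccc6)c(OCc6ccccc6)c4Oc4cc(OCc6ccccc6)c(O)c(OCc6ccccc6)c4)c(OCc6ccccc6)c3)c2)c(OCc6ccccc6)c1 | intermediate
37 | ABCDEFG aldehyde: 2,3,4-tris(benzyloxy)-6-(ABCDEF-oxy)benzaldehyde | O(Cc6ccccc6)c1cc(OCc6ccccc6)c(Oc2cc(OCc6ccccc6)c(OCc6ccccc6)c(Oc3cc(OCc6ccccc6)c(OCc6ccccc6)c(OCc6ccccc6)c3Oc3cc(OCc6ccccc6)c(Oc4cc(OCc6ccccc6)c(OCc6ccccc6)c(OCc6ccccc6)c4Oc4cc(OCc6ccccc6)c(Oc5cc(OCc6ccccc6)c(OCc6ccccc6)c(OCc6ccccc6)c5C=O)c(OCc6ccccc6)c4)c(OCc6ccccc6)c3)c2)c(OCc6ccccc6)c1 | intermediate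
38 | ABCDEFG formate: 2,3,4-tris(benzyloxy)-6-(ABCDEF-oxy)phenyl formate | O(Cc6ccccc6)c1cc(OCc6ccccc6)c(Oc2cc(OCc6ccccc6)c(OCc6ccccc6)c(Oc3cc(OCc6ccccc6)c(OCc6ccccc6)c(OCc6ccccc6)c3Oc3cc(OCc6ccccc6)c(Oc4cc(OCc6ccccc6)c(OCc6ccccc6)c(OCc6ccccc6)c4Oc4cc(OCc6ccccc6)c(Oc5cc(OCc6ccccc6)c(OCc6ccccc6)c(OCc6ccccc6)c5OC=O)c(OCc6ccccc6)c4)c(OCc6ccccc6)c3)c2)c(OCc6ccccc6)c1 | intermediate
39 | ABCDEFG phenol: 2,3,4-tris(benzyloxy)-6-(ABCDEF-oxy)phenol | O(Cc6ccccc6)c1cc(OCc6ccccc6)c(Oc2cc(OCc6ccccc6)c(OCc6ccccc6)c(Oc3cc(OCc6ccccc6)c(OCc6ccccc6)c(OCc6ccccc6)c3Oc3cc(OCc6ccccc6)c(Oc4cc(OCc6ccccc6)c(OCc6ccccc6)c(OCc6ccccc6)c4Oc4cc(OCc6ccccc6)c(Oc5cc(OCc6ccccc6)c(OCc6ccccc6)c(OCc6ccccc6)c5O)c(OCc6ccccc6)c4)c(OCc6ccccc6)c3)c2)c(OCc6ccccc6)c1 | intermediate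
40 | henicosa-O-benzyl octamer: 1,2,3-tris(benzyloxy)-5-(ABCDEFG-oxy)benzene (target with all 21 OH as OBn) | O(Cc6ccccc6)c1cc(OCc6ccccc6)c(Oc2cc(OCc6ccccc6)c(OCc6ccccc6)c(Oc3cc(OCc6ccccc6)c(OCc6ccccc6)c(OCc6ccccc6)c3Oc3cc(OCc6ccccc6)c(Oc4cc(OCc6ccccc6)c(OCc6ccccc6)c(OCc6ccccc6)c4Oc4cc(OCc6ccccc6)c(Oc5cc(OCc6ccccc6)c(OCc6ccccc6)c(OCc6ccccc6)c5Oc5cc(OCc6ccccc6)c(OCc6ccccc6)c(OCc6ccccc6)c5)c(OCc6ccccc6)c4)c(OCc6ccccc6)c3)c2)c(OCc6ccccc6)c1 | intermediate
41 | CNP0175816.0 | Oc1cc(O)c(Oc2cc(O)c(O)c(Oc3cc(O)c(O)c(O)c3Oc3cc(O)c(Oc4cc(O)c(O)c(O)c4Oc4cc(O)c(Oc5cc(O)c(O)c(O)c5Oc5cc(O)c(O)c(O)c5)c(O)c4)c(O)c3)c2)c(O)c1 | target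

**Totals**
Total step count: 26.
Longest linear sequence: 20 steps (steps 1–6, then 13–26, from diethyl malonate).

**Three steps most likely to fail, with fallbacks**

Step 11 (formylation of bromide 17). The ring is only moderately activated and the site is ortho to bromine, so the Vilsmeier reaction may be slow or incomplete. The fallback makes the C–C bond before the protecting groups are exchanged. It sets out from 15: Rieche formylation (Cl2CHOMe, TiCl4, CH2Cl2, 0 °C) at the only free ring position gives 6-bromo-2,3,4-trimethoxybenzaldehyde F1. BBr3 (CH2Cl2, −78 °C → rt) then gives 6-bromo-2,3,4-trihydroxybenzaldehyde F2. Benzylation (BnBr, K2CO3, DMF, 70 °C) gives 19, where the route resumes.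

Step 19 (the same bond type recurs in step 23). A phenol flanked by two benzyloxy groups must attack an ortho-substituted bromide on a large substrate, giving a tri-ortho-substituted diaryl ether; the coupling may stall. The fallback closes this hindered ether on monomers, where a large excess of partner and harsher conditions cost little, and then joins the resulting two-ring block through an unhindered bromide. It sets out from 21: Baeyer–Villiger oxidation (mCPBA, CH2Cl2; then K2CO3, MeOH) gives 4-bromo-2,6-bis(benzyloxy)phenyl formate F3 and from it 4-bromo-2,6-bis(benzyloxy)phenol F4. F4 is coupled with excess 19 (3 equiv, CuI, picolinic acid, K3PO4, DMSO, 110 °C); the para bromide of the electron-rich phenoxide is much less reactive than the ortho-formyl bromide of 19, so the product is 6-[4-bromo-2,6-bis(benzyloxy)phenoxy]-2,3,4-tris(benzyloxy)benzaldehyde F5. F5 (2 equiv) then arylates ABC phenol 27 under the conditions of step 25 and gives 31 directly, where the route resumes (28–30 are bypassed). The same block would serve with 33 to reach 37 if step 23 fails.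

Step 25 (last O-arylation). The bromide 17 is electron-rich and carries no activating group, and the phenol 39 is large and hindered. The fallback changes the aryl partner from electrophile to aryl-boron nucleophile in an oxidative coupling. It sets out from 17: Miyaura borylation (B2pin2, Pd(dppf)Cl2, KOAc, dioxane, 90 °C) gives 2-[3,4,5-tris(benzyloxy)phenyl]-4,4,5,5-tetramethyl-1,3,2-dioxaborolane F6. Chan–Lam coupling of F6 (3 equiv) with 39 (Cu(OAc)2, pyridine, B(OH)3, 4 Å MS, MeCN, dry air, 60 °C) gives 40, where the route resumes.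

**Further compounds**

F1 | step 11 | 6-bromo-2,3,4-trimethoxybenzaldehyde | COc1cc(Br)c(C=O)c(OC)c1OC
F2 | step 11 | 6-bromo-2,3,4-trihydroxybenzaldehyde | Oc1cc(Br)c(C=O)c(O)c1O
F3 | step 19 | 4-bromo-2,6-bis(benzyloxy)phenyl formate | O=COc1c(OCc2ccccc2)cc(Br)cc1OCc1ccccc1
F4 | step 19 | 4-bromo-2,6-bis(benzyloxy)phenol | Oc1c(OCc2ccccc2)cc(Br)cc1OCc1ccccc1
F5 | step 19 | 6-[4-bromo-2,6-bis(benzyloxy)phenoxy]-2,3,4-tris(benzyloxy)benzaldehyde | O=Cc1c(Oc2c(OCc3ccccc3)cc(Br)cc2OCc2ccccc2)cc(OCc2ccccc2)c(OCc2ccccc2)c1OCc1ccccc1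
F6 | step 25 | 2-[3,4,5-tris(benzyloxy)phenyl]-4,4,5,5-tetramethyl-1,3,2-dioxaborolane | CC1(C)OB(OC1(C)C)c1cc(OCc2ccccc2)c(OCc2ccccc2)c(OCc2ccccc2)c1
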